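**Retrosynthetic overview**
- The target is (2R)-2,8-dimethyl-2-[(4R,8S)-4,8,12-trimethyltridec-11-en-1-yl]chroman-6-ol. It is cut at C2'–C3' (copper-catalysed sp3–sp3 coupling of a chroman-2-ylethyl tosylate with a C3'–C13' Grignard reagent) and at C10'–C11' (copper-catalysed coupling of a C10' tosylate with 2-methylprop-1-enylmagnesium bromide).
- The feature the strategy rests on: C4' and C8' are methyl-bearing CH centres joined by the three methylenes C5'–C7', with no functional group nearby. This 1,5-dimethyl array is mapped onto C3 and C7 of a cyclooctanone (ring C3 = C4', C7 = C8', C2 = C3', C8 = C9', C1 = C10').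
- Both centres are set on the eight-membered carbocycle by two copper/phosphoramidite-catalysed dimethylzinc additions to cycloocta-2,7-dienone, using antipodal ligands to obtain the cis product. The second zinc enolate is trapped as the C1=C2 silyl enol ether, and ozonolysis of that bond opens the carbocycle to a chain with two different ends (C3' alcohol, C10' acid).
- Ring order: the eight-membered carbocycle comes from cyclooctanone and is cleaved in step 4; the benzene ring comes from methylhydroquinone; the dihydropyran ring is closed last within the chroman fragment by an enantioselective Wacker-type oxypalladation/carbonylation that sets C2. No alkene is hydrogenated anywhere, so the 11',12' alkene is never at risk.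

Key step: step 3

Assumption: the facial sense of both chiral ligands is taken from close analogues ((S,R,R)-phosphoramidite giving the (S) β-carbon as with cyclohex-2-enone; (S,S)-Bn-BOXAX giving the (S)-chroman-2-ylacetate); if either sense is opposite on these substrates, the antipodal ligand is used in that step.

Ligand L is (S)-1,1'-binaphthalene-2,2'-diyl N,N-bis[(R)-1-phenylethyl]phosphoramidite; ent-L is its (R,S,S) antipode. (S,S)-Bn-BOXAX is (aS)-2,2'-bis[(4S)-4-benzyl-4,5-dihydro-1,3-oxazol-2-yl]-1,1'-binaphthyl.

**Chain fragment**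

Step 1
Reactants: 1 cyclooctanone
Product: 2 (2Z,7Z)-cycloocta-2,7-dien-1-one
Conditions: IBX (4 equiv), DMSO/fluorobenzene (1:2), 75 °C
Reagents that add atoms: none
Why: Two successive IBX dehydrogenations of the ketone (oxidation through its enol form) should stop at the cross-conjugated dienone, which has no α-CH2 group left.

Step 2
Reactants: 2 (2Z,7Z)-cycloocta-2,7-dien-1-one; 3 dimethylzinc
Product: 5 (7S)-7-methylcyclooct-2-en-1-one, via methylzinc dienolate 4 (not isolated)
Conditions: Me2Zn (1.5 equiv), Cu(OTf)2 (2.5 mol%), L (5 mol%), toluene, −25 °C; then 1 M aq. HCl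
Reagents that add atoms: none
Why: Copper-catalysed asymmetric conjugate addition, in which the ligand-bound methylcopper species selects one face of either of the two homotopic enone units and so sets C7 (S), while the cross-conjugated zinc dienolate 4 cannot accept a second methyl group before the acidic quench returns the C2=C3 enone.

Step 3
Reactants: 5 (7S)-7-methylcyclooct-2-en-1-one; 3 dimethylzinc; 6 trimethylsilyl trifluoromethanesulfonate
Product: 8 {[cis-(3R,7S)-3,7-dimethylcyclooct-1-en-1-yl]oxy}trimethylsilane, via methylzinc enolate 7 (not isolated)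
Conditions: Me2Zn (1.5 equiv), Cu(OTf)2 (2.5 mol%), ent-L (5 mol%), toluene, −25 °C; then Me3SiOTf (2 equiv), −25 → 0 °C; Et3N, pentane, filtration through basic Al2O3
Reagents that add atoms: none
Why: Dimethylzinc reduces Cu(OTf)2 to monovalent copper, which binds the phosphoramidite, forms a π-complex with C2=C3 of 5 and transfers methyl to C3 by oxidative addition and reductive elimination, while zinc takes the enolate oxygen to give 7. The closest known reaction type is the copper/phosphoramidite conjugate addition of dialkylzinc reagents to cyclic enones with silyl triflate trapping of the zinc enolate. No ring is closed; one C–C bond (C3–CH3) and one stereocentre (C3, R) are formed. The C3 configuration is set by the ligand: the antipode of the ligand used in step 2 should deliver methyl to the face cis to the C7 methyl, since the remote C7 centre biases the flexible ring only weakly. The step needs face selectivity at C3 and regiochemical fidelity of the enolate, and the latter is secured by silylating 7 on oxygen in the same aprotic flask before any proton source can equilibrate C1=C2 with C1=C8. This regiodefined enol ether is what later tells apart the two ends of the otherwise meso cis-3,7-dimethyl ketone.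

Step 4
Reactants: 8 {[cis-(3R,7S)-3,7-dimethylcyclooct-1-en-1-yl]oxy}trimethylsilane
Product: 10 (3S,7R)-8-hydroxy-3,7-dimethyloctanoic acid, via silyl ester methoxy hydroperoxide 9 (not isolated)
Conditions: O3, CH2Cl2/MeOH (1:1), −78 °C; then NaBH4 (excess), −78 → 20 °C; 1 M aq. HCl
Reagents that add atoms: ozone, [O-][O+]=O; methanol, CO (enters 9 only)
Why: Ozonolysis of the electron-rich silyl enol ether gives the silyl ester at ring C1 and a carbonyl oxide at ring C2 that methanol traps as 9, and reduction with NaBH4 at low temperature followed by hydrolysis of the silyl ester should give the C8 alcohol and the C1 acid without enolising the adjacent methyl-bearing centre.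

Step 5
Reactants: 10 (3S,7R)-8-hydroxy-3,7-dimethyloctanoic acid
Product: 11 methyl (3S,7R)-8-hydroxy-3,7-dimethyloctanoate
Conditions: MeOH, p-TsOH·H2O (5 mol%), 65 °C
Reagents that add atoms: methanol, CO
Why: Fischer esterification converts only the carboxylic acid, leaves the primary alcohol free, and a nine-membered lactone is not expected to form.

Step 6
Reactants: 11 methyl (3S,7R)-8-hydroxy-3,7-dimethyloctanoate
Product: 12 methyl (3S,7R)-8-chloro-3,7-dimethyloctanoate
Conditions: PPh3, N-chlorosuccinimide, CH2Cl2, 0 → 20 °C
Reagents that add atoms: N-chlorosuccinimide, O=C1CCC(=O)N1Cl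
Why: Appel-type chlorination (SN2 displacement of the alkoxyphosphonium ion at the primary carbon) installs at C3' a chloride that is inert to hydride at low temperature and to copper-catalysed Grignard coupling, yet can later be turned into a Grignard reagent.

Step 7
Reactants: 12 methyl (3S,7R)-8-chloro-3,7-dimethyloctanoate
Product: 13 (3S,7R)-8-chloro-3,7-dimethyloctan-1-ol
Conditions: DIBAL-H (2.5 equiv), CH2Cl2, −78 → 0 °C; aq. potassium sodium tartrate
Reagents that add atoms: none
Why: Hydride reduction of the ester to the primary alcohol with DIBAL-H, which should not touch the alkyl chloride at these temperatures.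

Step 8
Reactants: 13 (3S,7R)-8-chloro-3,7-dimethyloctan-1-ol
Product: 14 (3S,7R)-8-chloro-3,7-dimethyloctyl 4-methylbenzenesulfonate
Conditions: TsCl, Et3N, DMAP (cat.), CH2Cl2, 0 → 20 °C
Reagents that add atoms: 4-methylbenzenesulfonyl chloride, Cc1ccc(cc1)S(Cl)(=O)=O
Why: O-Sulfonylation of the unhindered primary alcohol turns C10' into the only reactive electrophilic site of the chain.

Step 9
Reactants: 14 (3S,7R)-8-chloro-3,7-dimethyloctyl 4-methylbenzenesulfonate; 15 2-methylprop-1-enylmagnesium bromide
Product: 16 (2R,6S)-1-chloro-2,6,10-trimethylundec-9-ene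
Conditions: 15 (2.5 equiv), Li2CuCl4 (5 mol%), THF, −20 → 20 °C
Reagents that add atoms: none
Why: Copper-catalysed Grignard cross-coupling (Kochi type, sp3–sp2) displaces the primary tosylate with the alkenyl group to form C10'–C11', while the β-branched primary chloride should stay inert under these conditions.

**Chroman fragment**

Step 10
Reactants: 17 methylhydroquinone
Product: 18 2-methyl-4-[(triisopropylsilyl)oxy]phenol
Conditions: i-Pr3SiCl (1.0 equiv), imidazole, DMF, 0 °C
Reagents that add atoms: chlorotriisopropylsilane, CC(C)[Si](Cl)(C(C)C)C(C)C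
Why: Silylation with a bulky silyl chloride should favour the hydroxyl group that has no ortho substituent, and the minor regioisomer and bis-silyl ether are removed by chromatography.

Step 11
Reactants: 18 2-methyl-4-[(triisopropylsilyl)oxy]phenol
Product: 19 2-bromo-6-methyl-4-[(triisopropylsilyl)oxy]phenol
Conditions: N-bromosuccinimide (1.0 equiv), i-Pr2NH (10 mol%), CH2Cl2, −20 → 0 °C
Reagents that add atoms: N-bromosuccinimide, O=C1CCC(=O)N1Br
Why: Amine-mediated electrophilic aromatic bromination goes ortho to the free hydroxyl group, the stronger donor, at the only open ortho position, while the bulky silyloxy group shields its own two neighbours.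

Step 12
Reactants: 19 2-bromo-6-methyl-4-[(triisopropylsilyl)oxy]phenol; 20 4-bromo-2-methylbut-1-ene
Product: 22 2-methyl-6-(3-methylbut-3-en-1-yl)-4-[(triisopropylsilyl)oxy]phenol, via homoallylzinc bromide 21 (not isolated)
Conditions: 20, Zn dust, LiCl, THF, 50 °C; then 19, Pd(OAc)2 (2 mol%), SPhos (4 mol%), THF, 25 °C, slow addition of 21 (1.5 equiv)
Reagents that add atoms: zinc, [Zn] (enters 21 only)
Why: Negishi coupling of a primary alkylzinc halide with the aryl bromide under Pd(OAc)2/SPhos, a catalyst system known to tolerate free phenols when the zinc reagent is added slowly, forms the aryl–CH2 bond at the position fixed by the bromine.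

Step 13
Reactants: 22 2-methyl-6-(3-methylbut-3-en-1-yl)-4-[(triisopropylsilyl)oxy]phenol
Product: 23 methyl 2-{(2S)-2,8-dimethyl-6-[(triisopropylsilyl)oxy]chroman-2-yl}acetate
Conditions: Pd(OCOCF3)2 (5 mol%), (S,S)-Bn-BOXAX (20 mol%), p-benzoquinone (4 equiv), CO (1 atm), MeOH, 25 °C
Reagents that add atoms: carbon monoxide, [C-]#[O+]; methanol, CO
Why: Enantioselective domino Wacker-type oxypalladation/carbonylation, in which the phenol oxygen adds to the 1,1-disubstituted alkene bound to divalent palladium carrying the chiral bis(oxazoline), closing the dihydropyran ring 6-exo-trig and setting C2 (S) under ligand control, after which the alkylpalladium (no β-hydrogen) inserts CO, is methanolysed to the ester, and p-benzoquinone reoxidises zerovalent palladium.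

Step 14
Reactants: 23 methyl 2-{(2S)-2,8-dimethyl-6-[(triisopropylsilyl)oxy]chroman-2-yl}acetate
Product: 24 2-{(2S)-2,8-dimethyl-6-[(triisopropylsilyl)oxy]chroman-2-yl}ethan-1-ol
Conditions: DIBAL-H (2.5 equiv), CH2Cl2, −78 → 0 °C; aq. potassium sodium tartrate
Reagents that add atoms: none
Why: Hydride reduction of the ester to the primary alcohol with DIBAL-H, chosen because it should leave the aryl silyl ether intact.

Step 15
Reactants: 24 2-{(2S)-2,8-dimethyl-6-[(triisopropylsilyl)oxy]chroman-2-yl}ethan-1-ol
Product: 25 2-{(2S)-2,8-dimethyl-6-[(triisopropylsilyl)oxy]chroman-2-yl}ethyl 4-methylbenzenesulfonate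
Conditions: TsCl, Et3N, DMAP (cat.), CH2Cl2, 0 → 20 °C
Reagents that add atoms: 4-methylbenzenesulfonyl chloride, Cc1ccc(cc1)S(Cl)(=O)=O
Why: O-Sulfonylation of the primary alcohol gives an unhindered primary electrophile at C2' without touching the quaternary C2 centre.

**Fragment union**

Step 16
Reactants: 16 (2R,6S)-1-chloro-2,6,10-trimethylundec-9-ene; 25 2-{(2S)-2,8-dimethyl-6-[(triisopropylsilyl)oxy]chroman-2-yl}ethyl 4-methylbenzenesulfonate
Product: 27 triisopropyl({(2R)-2,8-dimethyl-2-[(4R,8S)-4,8,12-trimethyltridec-11-en-1-yl]chroman-6-yl}oxy)silane, via alkylmagnesium chloride 26 (not isolated)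
Conditions: 16, Mg turnings, BrCH2CH2Br (cat.), THF, 65 °C; then 25, Li2CuCl4 (5 mol%), THF, −78 → 20 °C
Reagents that add atoms: magnesium, [Mg] (enters 26 only)
Why: Magnesium insertion into the primary chloride followed by copper-catalysed sp3–sp3 Grignard cross-coupling (Fouquet–Schlosser type) with the primary tosylate forms C2'–C3' without touching any stereocentre, the trisubstituted alkene or the hindered aryl silyl ether.

Step 17
Reactants: 27 triisopropyl({(2R)-2,8-dimethyl-2-[(4R,8S)-4,8,12-trimethyltridec-11-en-1-yl]chroman-6-yl}oxy)silane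
Product: 28 (2R)-2,8-dimethyl-2-[(4R,8S)-4,8,12-trimethyltridec-11-en-1-yl]chroman-6-ol
Conditions: n-Bu4NF (1.2 equiv), AcOH (1.2 equiv), THF, 0 °C, under argon
Reagents that add atoms: none
Why: Fluoride-induced cleavage of the aryl silyl ether, buffered with acetic acid so that the electron-rich phenoxide is not exposed to air oxidation, frees the 6-hydroxyl group and leaves the alkene and all three stereocentres unchanged.

**Compound list**
1 | cyclooctanone | O=C1CCCCCCC1 | starting material
2 | (2Z,7Z)-cycloocta-2,7-dien-1-one | O=C1C=CCCCC=C1 | intermediate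
3 | dimethylzinc | C[Zn]C | starting material
4 | methylzinc (7S)-7-methylcycloocta-1(8),2-dien-1-olate | C[Zn]OC1=C[C@@H](C)CCCC=C1 | intermediate
5 | (7S)-7-methylcyclooct-2-en-1-one | O=C1C=CCCC[C@H](C)C1 | intermediate
6 | trimethylsilyl trifluoromethanesulfonate | C[Si](C)(C)OS(=O)(=O)C(F)(F)F | starting material
7 | methylzinc cis-(3R,7S)-3,7-dimethylcyclooct-1-en-1-olate | C[Zn]OC1=C[C@H](C)CCC[C@H](C)C1 | intermediate
8 | {[cis-(3R,7S)-3,7-dimethylcyclooct-1-en-1-yl]oxy}trimethylsilane | C[Si](C)(C)OC1=C[C@H](C)CCC[C@H](C)C1 | intermediate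
9 | trimethylsilyl (3S,7R)-8-hydroperoxy-8-methoxy-3,7-dimethyloctanoate (both C8 epimers) | COC(OO)[C@H](C)CCC[C@H](C)CC(=O)O[Si](C)(C)C | intermediate
10 | (3S,7R)-8-hydroxy-3,7-dimethyloctanoic acid | OC[C@H](C)CCC[C@H](C)CC(=O)O | intermediate
11 | methyl (3S,7R)-8-hydroxy-3,7-dimethyloctanoate | OC[C@H](C)CCC[C@H](C)CC(=O)OC | intermediate
12 | methyl (3S,7R)-8-chloro-3,7-dimethyloctanoate | ClC[C@H](C)CCC[C@H](C)CC(=O)OC | intermediate
13 | (3S,7R)-8-chloro-3,7-dimethyloctan-1-ol | ClC[C@H](C)CCC[C@H](C)CCO | intermediate
14 | (3S,7R)-8-chloro-3,7-dimethyloctyl 4-methylbenzenesulfonate | ClC[C@H](C)CCC[C@H](C)CCOS(=O)(=O)c1ccc(C)cc1 | intermediate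
15 | 2-methylprop-1-enylmagnesium bromide | CC(C)=C[Mg]Br | starting material
16 | (2R,6S)-1-chloro-2,6,10-trimethylundec-9-ene | ClC[C@H](C)CCC[C@H](C)CCC=C(C)C | intermediate
17 | methylhydroquinone (2-methylbenzene-1,4-diol) | Cc1cc(O)ccc1O | starting material
18 | 2-methyl-4-[(triisopropylsilyl)oxy]phenol | Cc1cc(O[Si](C(C)C)(C(C)C)C(C)C)ccc1O | intermediate
19 | 2-bromo-6-methyl-4-[(triisopropylsilyl)oxy]phenol | Cc1cc(O[Si](C(C)C)(C(C)C)C(C)C)cc(Br)c1O | intermediate
20 | 4-bromo-2-methylbut-1-ene | C=C(C)CCBr | starting material
21 | (3-methylbut-3-en-1-yl)zinc bromide | C=C(C)CC[Zn]Br | intermediate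
22 | 2-methyl-6-(3-methylbut-3-en-1-yl)-4-[(triisopropylsilyl)oxy]phenol | Cc1cc(O[Si](C(C)C)(C(C)C)C(C)C)cc(CCC(C)=C)c1O | intermediate
23 | methyl 2-{(2S)-2,8-dimethyl-6-[(triisopropylsilyl)oxy]chroman-2-yl}acetate | COC(=O)C[C@]1(C)CCc2cc(O[Si](C(C)C)(C(C)C)C(C)C)cc(C)c2O1 | intermediate
24 | 2-{(2S)-2,8-dimethyl-6-[(triisopropylsilyl)oxy]chroman-2-yl}ethan-1-ol | OCC[C@]1(C)CCc2cc(O[Si](C(C)C)(C(C)C)C(C)C)cc(C)c2O1 | intermediate
25 | 2-{(2S)-2,8-dimethyl-6-[(triisopropylsilyl)oxy]chroman-2-yl}ethyl 4-methylbenzenesulfonate | Cc1ccc(cc1)S(=O)(=O)OCC[C@]1(C)CCc2cc(O[Si](C(C)C)(C(C)C)C(C)C)cc(C)c2O1 | intermediate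
26 | [(2R,6S)-2,6,10-trimethylundec-9-en-1-yl]magnesium chloride | Cl[Mg]C[C@H](C)CCC[C@H](C)CCC=C(C)C | intermediate
27 | triisopropyl({(2R)-2,8-dimethyl-2-[(4R,8S)-4,8,12-trimethyltridec-11-en-1-yl]chroman-6-yl}oxy)silane | CC(C)=CCC[C@@H](C)CCC[C@@H](C)CCC[C@]1(C)CCc2cc(O[Si](C(C)C)(C(C)C)C(C)C)cc(C)c2O1 | intermediate
28 | (2R)-2,8-dimethyl-2-[(4R,8S)-4,8,12-trimethyltridec-11-en-1-yl]chroman-6-ol | CC(C)=CCC[C@@H](C)CCC[C@@H](C)CCC[C@]1(C)CCc2cc(O)cc(C)c2O1 | target

**Step count**
Total: 17 steps. Longest linear sequence: 11 steps (steps 1–9, 16, 17); the chroman branch is steps 10–15.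

**Steps most likely to fail**

Step 3. The zinc enolate may exchange protons with unreacted ketone before or during silylation, or the trimethylsilyl enol ether may hydrolyse on isolation. Because the cis-dimethyl ketone is meso, any shift of the double bond to C1=C8 would erode the enantiomeric purity of the chain; weak ligand control over the C3 face would add the trans isomer. The fallback sets out from 5 and returns at 8. The same copper-catalysed methyl addition is run with an aqueous acidic quench to give the meso ketone cis-(3R,7S)-3,7-dimethylcyclooctan-1-one F1. F1 is then desymmetrised by enantiotopic-group-selective deprotonation with a homochiral lithium amide (lithium bis[(R)-1-phenylethyl]amide or its antipode, whichever removes the C2 proton, with LiCl and Me3SiCl present, THF, −100 °C), which silylates the kinetic enolate in situ to 8. The absolute sense of the chain then depends on the base and not on the handling of the zinc enolate.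

Step 13. The oxypalladation may discriminate poorly between the two faces of an alkene whose substituents differ only in chain length, on a phenol that has not been tested with this ligand. The fallback sets out from 22 and returns at 24, replacing asymmetric catalysis by resolution. The same cyclocarbonylation is run with pyridine as achiral ligand (Pd(OCOCF3)2, p-benzoquinone, CO, MeOH) to give racemic methyl 2-{2,8-dimethyl-6-[(triisopropylsilyl)oxy]chroman-2-yl}acetate F2. DIBAL-H reduction gives racemic 2-{2,8-dimethyl-6-[(triisopropylsilyl)oxy]chroman-2-yl}ethan-1-ol F3, and the enantiomers are separated by preparative chromatography on a cellulose tris(3,5-dimethylphenylcarbamate) phase to give 24.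

Step 16. Magnesium insertion into the β-branched primary chloride may be slow and accompanied by Wurtz-type homocoupling, or the displacement of the tosylate may be sluggish with competing reduction or elimination, which would waste both advanced fragments. The fallback sets out from 25 and 16 and returns at 27, replacing the Grignard coupling by sulfone alkylation and reductive desulfonylation. Tosylate 25 with PhSO2Na in DMF at 60 °C gives the sulfone triisopropyl({(2S)-2,8-dimethyl-2-[2-(phenylsulfonyl)ethyl]chroman-6-yl}oxy)silane F4. Chloride 16 with NaI in refluxing butan-2-one (Finkelstein exchange) gives (2R,6S)-1-iodo-2,6,10-trimethylundec-9-ene F5. Deprotonation of F4 with n-BuLi in THF/DMPU at −78 °C and alkylation with F5 gives the C2'-phenylsulfonyl derivative of 27 F6 as both C2' epimers. Reductive desulfonylation with Na(Hg) and Na2HPO4 in MeOH at −20 °C removes the sulfonyl group without affecting the trisubstituted alkene and gives 27.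

**Further compounds**
F1 | step 3 | cis-(3R,7S)-3,7-dimethylcyclooctan-1-one (meso) | O=C1C[C@H](C)CCC[C@H](C)C1
F2 | step 13 | racemic methyl 2-{2,8-dimethyl-6-[(triisopropylsilyl)oxy]chroman-2-yl}acetate | COC(=O)CC1(C)CCc2cc(O[Si](C(C)C)(C(C)C)C(C)C)cc(C)c2O1
F3 | step 13 | racemic 2-{2,8-dimethyl-6-[(triisopropylsilyl)oxy]chroman-2-yl}ethan-1-ol | OCCC1(C)CCc2cc(O[Si](C(C)C)(C(C)C)C(C)C)cc(C)c2O1
F4 | step 16 | triisopropyl({(2S)-2,8-dimethyl-2-[2-(phenylsulfonyl)ethyl]chroman-6-yl}oxy)silane | O=S(=O)(CC[C@]1(C)CCc2cc(O[Si](C(C)C)(C(C)C)C(C)C)cc(C)c2O1)c1ccccc1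
F5 | step 16 | (2R,6S)-1-iodo-2,6,10-trimethylundec-9-ene | IC[C@H](C)CCC[C@H](C)CCC=C(C)C
F6 | step 16 | C2'-phenylsulfonyl derivative of 27 (both C2' epimers) | CC(C)=CCC[C@@H](C)CCC[C@@H](C)CC(C[C@]1(C)CCc2cc(O[Si](C(C)C)(C(C)C)C(C)C)cc(C)c2O1)S(=O)(=O)c1ccccc1
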